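The runs stem from a simulated flask for substances that don't exist, and the scatter is random.

The flask cannot turn its Z wholly into J: each J holds 3 X, so 1.0 M of Z asks for 3.00 M of X, and the 2.00 M charged is less. X is the limiting reagent, and I keep its books by what it fails to supply.

| setting | dawn | spring | flask |
|---|---|---|---|
| Z | 0.67 M | 1.5 M | 1.0 M |
| X | 2 M | 2 M | 2.00 M |
| remark | run made earlier | run made earlier |  |
| time |  |  | 80 min |

| run | time / min | E / % | G / % |
|---|---|---|---|
| dawn | 15.0 | 4.2 | 15.9 |
| dawn | 30.0 | 2.2 | 9.0 |
| dawn | 40.0 | 1.3 | 6.5 |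
| dawn | 60.0 | 1.5 | 4.5 |
| dawn | 80.0 | 0.7 | 4.0 |
| dawn | 90.0 | 0 | 2.5 |
| spring | 15.0 | 14.8 | 26.5 |
| spring | 30.0 | 11.9 | 25.1 |
| spring | 40.0 | 10.7 | 26.0 |
| spring | 60.0 | 7.7 | 26.2 |
| spring | 80.0 | 7.7 | 25.5 |
| spring | 90.0 | 6.2 | 26.7 |

(each reading ± 0.5 percentage points)

- a species is counted by the Z in it: one D counts as two
- on the list of suspects stand: Z + X -> E; Z + E -> D; X + E -> G; X + G -> J

The zero of my scale is 3 X per Z, the charge that J just uses up. The X missing from that zero, per Z charged, is 100% for the flask; I call it the tris shortfall. Free Z lacks 3 X, E lacks 2, G lacks one, D counted by its Z lacks 5/2, and X still free pays back: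

shortfall = 3[Z] + 2[E] + [G] + 5[D]/2 − [X]

The dawn run stands almost at the zero, with a shortfall of 1.49%, and at 90.0 min its E and G enter for 2.50%. The spring run owes 167%; at 90.0 min its E and G enter for 39.1%, so at least 128% lies in Z and D. The shortfall of the flask is larger than dawn's and smaller than spring's, but the ledger gives the sum of the entries, not E by itself.

- equivalents of X to Z, everything else as given, that leave most E at 80 min
- the amount of E then, in percent of the Z charged
- the amount of E with the amounts as given

The forecast gives 6.8%, and 8.3% at 1.25 equiv: “Z + E → D then takes E to about 7% at 80 min”.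

The flask gives 7.31%, and 9.20% at 1.36 equiv, each within the margin of the forecast.

    Z + X → E (k = 0.00411 /M/s)
    Z + E → D (k = 5.71 × 10⁻⁴ /M/s)
    X + E → G (k = 0.00956 /M/s)
    X + G → J (k = 0.00528 /M/s)

By X + E → G alone, at the concentrations as charged, E has a half-life of 0.60 min, short against 80 min. By the same path at 80.0 min, with X in the flask at 0% of its charge, that half-life is 12000 h. The entries of the flask then add to 100% against a shortfall of 100%. With 1.7 M of Z the shortfall is 182%, the entries add to 182%, and E among them stands at 5.72%.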